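**Plan**
Retrosynthetic cuts, in order: the two O–allyl bonds (acid and phenol protection); C-3–CH2OH back to a C-3 N-acyl-(R)-4-benzyloxazolidinone; the C-2–C-3 bond of dioxane ring C, which opens the ring to a catechol bis(OCH2) ether; then the O-4–CH2 bond, the cinnamate C=C and the O-1–CH2 bond.
Forward: the ring A benzyl chloride goes onto the 4-OH of 3,4-dihydroxybenzaldehyde (later O-1), and olefination adds the acrylate. A bromoacetyl imide then goes onto the 3-OH (later O-4), and ring C, the only ring to be built, is closed last by a dehydrogenative C–C coupling of the two OCH2 carbons.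
Enabling feature: C-2 is bound to O-1 and stands para to the C-4 oxygen of ring A, so hydride loss gives an oxocarbenium ion that is an O-alkylated p-quinone methide with no β-hydrogen. C-3 bears a CH2OH that, raised to the imide level, makes C-3 an enolate carbon, so two carbons of like (donor) polarity are joined by oxidation.
Stereochemistry: C-3 comes from the auxiliary (chelated Z titanium enolate), C-2 from the diequatorial half-chair closure backed by the thermodynamic trans preference, and the E alkene from the stabilised phosphonate.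
Helpers and their removal: the imide and auxiliary leave in step 8 (NaBH4, which gives the CH2OH); both allyl groups leave in step 9.

Key step: step 7

Remark on the chemistry: locants follow 2,3-dihydro-1,4-benzodioxine numbering (O-1, C-2 with ring A, C-3 with CH2OH, O-4, acrylate at C-6). Ring A is the guaiacyl ring, ring B the benzo ring, ring C the dioxane ring. The target is read as the trans-(2R,3R) isomer with an E acrylic acid.

Step 1
Reactants: 1 vanillyl alcohol (4-hydroxy-3-methoxybenzyl alcohol)
Product: 2 4-(allyloxy)-3-methoxybenzyl alcohol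
Conditions: allyl bromide, K2CO3, acetone, reflux
Reagents that add atoms: allyl bromide, C=CCBr
Why: Williamson ether synthesis in which K2CO3 ionises only the phenol, so the benzylic alcohol stays free and no stereocentre is involved.

Step 2
Reactants: 2 4-(allyloxy)-3-methoxybenzyl alcohol
Product: 3 4-(allyloxy)-3-methoxybenzyl chloride
Conditions: SOCl2, CH2Cl2, 0 °C; used crude
Reagents that add atoms: thionyl chloride, O=S(Cl)Cl
Why: Chlorodehydroxylation of an electron-rich benzylic alcohol with SOCl2 is fast at 0 °C, and the labile chloride is carried on without purification.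

Step 3
Reactants: 4 3,4-dihydroxybenzaldehyde; 3 4-(allyloxy)-3-methoxybenzyl chloride
Product: 5 4-{[4-(allyloxy)-3-methoxyphenyl]methoxy}-3-hydroxybenzaldehyde
Conditions: NaHCO3, DMF, 40 °C
Reagents that add atoms: none
Why: Regioselective Williamson alkylation, since the 4-OH para to the formyl group is the more acidic one and is the only one ionised by the weak base NaHCO3.

Step 4
Reactants: 5 4-{[4-(allyloxy)-3-methoxyphenyl]methoxy}-3-hydroxybenzaldehyde; 6 allyl diethylphosphonoacetate
Product: 7 allyl (E)-3-(4-{[4-(allyloxy)-3-methoxyphenyl]methoxy}-3-hydroxyphenyl)acrylate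
Conditions: LiCl, DBU, MeCN, rt
Reagents that add atoms: none
Why: Horner–Wadsworth–Emmons olefination in its mild LiCl/amine variant, where the stabilised phosphonate gives the E alkene and the free phenol only costs one more equivalent of base.

Step 5
Reactants: 8 (R)-4-benzyloxazolidin-2-one; 9 bromoacetyl bromide
Product: 11 (R)-4-benzyl-3-(2-bromoacetyl)oxazolidin-2-one, via N-lithio oxazolidinone 10 (not isolated)
Conditions: n-BuLi, THF, −78 °C; then 9, −78 to 0 °C
Reagents that add atoms: none
Why: N-acylation of the lithiated oxazolidinone at the acyl bromide, which is far more reactive than the alkyl bromide, with the stereocentre of 8 untouched.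

Step 6
Reactants: 7 allyl (E)-3-(4-{[4-(allyloxy)-3-methoxyphenyl]methoxy}-3-hydroxyphenyl)acrylate; 11 (R)-4-benzyl-3-(2-bromoacetyl)oxazolidin-2-one
Product: 12 allyl (E)-3-(4-{[4-(allyloxy)-3-methoxyphenyl]methoxy}-3-{2-[(R)-4-benzyl-2-oxooxazolidin-3-yl]-2-oxoethoxy}phenyl)acrylate
Conditions: K2CO3, acetone, rt
Reagents that add atoms: none
Why: Williamson alkylation in which the α-bromo imide is a strongly activated SN2 electrophile, so the weakly basic phenoxide should attack carbon faster than the imide carbonyl.

Step 7
Reactants: 12 allyl (E)-3-(4-{[4-(allyloxy)-3-methoxyphenyl]methoxy}-3-{2-[(R)-4-benzyl-2-oxooxazolidin-3-yl]-2-oxoethoxy}phenyl)acrylate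
Product: 15 allyl (E)-3-{(2R,3S)-2-[4-(allyloxy)-3-methoxyphenyl]-3-[(R)-4-benzyl-2-oxooxazolidine-3-carbonyl]-2,3-dihydro-1,4-benzodioxin-6-yl}acrylate (trans), via DDQH mixed acetal 13 (not isolated), via oxocarbenium titanium enolate 14 (not isolated)
Conditions: DDQ (1.0 equiv), 4 Å molecular sieves, CH2Cl2, rt; then −78 °C, TiCl4 (2.5 equiv); then i-Pr2NEt (2.5 equiv), −78 to −20 °C; aq NH4Cl
Reagents that add atoms: none
Why: Proposed new method: DDQ abstracts hydride from the only C–H flanked by an ether oxygen (later O-1) and the p-allyloxy-substituted ring A, giving an aryloxy-stabilised p-alkoxybenzyl cation (an O-allylated p-quinone methide) stored as its DDQH adduct 13; TiCl4 re-ionises 13 and, with i-Pr2NEt, soft-enolises the bidentately bound imide to the chelated Z enolate 14, whose C-3 attacks C-2. The closest known reaction types are the DDQ-induced oxidative C–H cleavage of p-alkoxybenzyl ethers with capture of the oxocarbenium ion by a tethered carbon nucleophile, and the alkylation of titanium enolates of N-acyloxazolidinones by SN1-type electrophiles (acetals, orthoesters, α-chloro ethers); their merger on an aryl benzyl ether to close a 1,4-dioxane ring is new. Ring C closes in a 6-(enolexo)-endo-trig mode, with the C=O+ bond inside and the enolate C=C outside the forming ring. C-3 is set by the auxiliary, because in the chelated enolate the benzyl group of the (R)-oxazolidinone covers one face and the tethered cation is taken up on the other, which gives 3S in 15 (3R once the acyl group has become CH2OH). C-2 is set by the half-chair transition state, in which the E oxocarbenium ion places ring A and the anti aryl vinyl ether conformer places the acyl group pseudo-equatorially (trans), and reversible Lewis-acid ionisation of the C-2–O-1 bond can only drain a cis isomer to the more stable trans one because C-3 is untouched. The step needs site-selective oxidation without over-oxidation: the OCH2C=O hydrogens are deactivated by the carbonyl group, the monosubstituted allyl groups are much slower hydride donors, the cation has no β-hydrogen to lose, and all DDQ is spent before the oxidisable product 15 appears.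

Step 8
Reactants: 15 allyl (E)-3-{(2R,3S)-2-[4-(allyloxy)-3-methoxyphenyl]-3-[(R)-4-benzyl-2-oxooxazolidine-3-carbonyl]-2,3-dihydro-1,4-benzodioxin-6-yl}acrylate
Product: 16 allyl (E)-3-{(2R,3R)-2-[4-(allyloxy)-3-methoxyphenyl]-3-(hydroxymethyl)-2,3-dihydro-1,4-benzodioxin-6-yl}acrylate
Conditions: NaBH4, THF–H2O, 0 °C to rt
Reagents that add atoms: none
Why: Reductive cleavage of an N-acyloxazolidinone, in which hydride attacks the exocyclic imide carbonyl much faster than the conjugated allyl ester, both stereocentres keep their geometry (the C-3 descriptor changes only by priority) and 8 is recovered.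

Step 9
Reactants: 16 allyl (E)-3-{(2R,3R)-2-[4-(allyloxy)-3-methoxyphenyl]-3-(hydroxymethyl)-2,3-dihydro-1,4-benzodioxin-6-yl}acrylate
Product: 17 (E)-3-[(2R,3R)-2-(4-hydroxy-3-methoxyphenyl)-3-(hydroxymethyl)-2,3-dihydro-1,4-benzodioxin-6-yl]acrylic acid (target)
Conditions: Pd(PPh3)4 (cat.), morpholine, THF, rt; dilute citric acid work-up
Reagents that add atoms: none
Why: Tsuji–Trost deallylation, in which zerovalent palladium ionises both the allyl ester and the allyl aryl ether and morpholine takes up the allyl groups under nearly neutral conditions that leave the alkene, the alcohol and both stereocentres alone.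

**Compound list**
1 | vanillyl alcohol | COc1cc(CO)ccc1O | starting material
2 | 4-(allyloxy)-3-methoxybenzyl alcohol | C=CCOc1ccc(CO)cc1OC | intermediate
3 | 4-(allyloxy)-3-methoxybenzyl chloride | C=CCOc1ccc(CCl)cc1OC | intermediate
4 | 3,4-dihydroxybenzaldehyde | O=Cc1ccc(O)c(O)c1 | starting material
5 | 4-{[4-(allyloxy)-3-methoxyphenyl]methoxy}-3-hydroxybenzaldehyde | C=CCOc1ccc(COc2ccc(C=O)cc2O)cc1OC | intermediate
6 | allyl diethylphosphonoacetate | C=CCOC(=O)CP(=O)(OCC)OCC | starting material
7 | allyl (E)-3-(4-{[4-(allyloxy)-3-methoxyphenyl]methoxy}-3-hydroxyphenyl)acrylate | C=CCOC(=O)/C=C/c1ccc(OCc2ccc(OCC=C)c(OC)c2)c(O)c1 | intermediate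
8 | (R)-4-benzyloxazolidin-2-one | O=C1N[C@H](Cc2ccccc2)CO1 | starting material
9 | bromoacetyl bromide | O=C(Br)CBr | starting material
10 | N-lithio-(R)-4-benzyloxazolidin-2-one (not isolated) | [Li]N1[C@H](Cc2ccccc2)COC1=O | intermediate
11 | (R)-4-benzyl-3-(2-bromoacetyl)oxazolidin-2-one | O=C(CBr)N1[C@H](Cc2ccccc2)COC1=O | intermediate
12 | allyl (E)-3-(4-{[4-(allyloxy)-3-methoxyphenyl]methoxy}-3-{2-[(R)-4-benzyl-2-oxooxazolidin-3-yl]-2-oxoethoxy}phenyl)acrylate | C=CCOC(=O)/C=C/c1ccc(OCc2ccc(OCC=C)c(OC)c2)c(OCC(=O)N2[C@H](Cc3ccccc3)COC2=O)c1 | intermediate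
13 | DDQH mixed acetal of 12 at the ring A benzylic carbon, both epimers (not isolated) | C=CCOC(=O)/C=C/c1ccc(OC(Oc2c(Cl)c(Cl)c(O)c(C#N)c2C#N)c2ccc(OCC=C)c(OC)c2)c(OCC(=O)N2[C@H](Cc3ccccc3)COC2=O)c1 | intermediate
14 | aryl oxocarbenium ion carrying the trichlorotitanium Z enolate of the imide, counter-ion drawn as chloride (not isolated) | C=CCOC(=O)/C=C/c1ccc([O+]=Cc2ccc(OCC=C)c(OC)c2)c(O/C=C(\O[Ti](Cl)(Cl)Cl)N2[C@H](Cc3ccccc3)COC2=O)c1.[Cl-] | intermediate
15 | allyl (E)-3-{(2R,3S)-2-[4-(allyloxy)-3-methoxyphenyl]-3-[(R)-4-benzyl-2-oxooxazolidine-3-carbonyl]-2,3-dihydro-1,4-benzodioxin-6-yl}acrylate (trans) | COc1cc([C@H]2Oc3ccc(/C=C/C(=O)OCC=C)cc3O[C@@H]2C(=O)N2[C@H](Cc3ccccc3)COC2=O)ccc1OCC=C | intermediate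
16 | allyl (E)-3-{(2R,3R)-2-[4-(allyloxy)-3-methoxyphenyl]-3-(hydroxymethyl)-2,3-dihydro-1,4-benzodioxin-6-yl}acrylate | COc1cc([C@H]2Oc3ccc(/C=C/C(=O)OCC=C)cc3O[C@@H]2CO)ccc1OCC=C | intermediate
17 | (E)-3-[(2R,3R)-2-(4-hydroxy-3-methoxyphenyl)-3-(hydroxymethyl)-2,3-dihydro-1,4-benzodioxin-6-yl]acrylic acid | COc1cc([C@H]2Oc3ccc(/C=C/C(=O)O)cc3O[C@@H]2CO)ccc1O | target

Total step count: 9. Longest linear sequence: 8 (steps 1, 2, 3, 4, 6, 7, 8, 9).

**Steps most likely to fail**

Step 7 (bears the label "Proposed new method:"). Several processes may interfere: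
- Traces of water may capture the cation and cleave the ring A benzyl ether.
- The ring B aryloxide may depart instead of the DDQH oxide on re-ionisation.
- Enolisation may be too slow relative to intermolecular arene attack on the cation.
- Facial selectivity may erode if closure runs through a non-chelated enol.
- C-3 may lose a proton after ring re-opening.

The fallback sets out from 12 and comes back at 15. It makes the C-2–C-3 bond between two molecules by known chemistry and then closes ring C at the C-2–O-1 bond. Compound 12 is cleaved with DDQ in wet CH2Cl2 (ordinary oxidative removal of a p-alkoxybenzyl ether). This gives allyl (E)-3-(3-{2-[(R)-4-benzyl-2-oxooxazolidin-3-yl]-2-oxoethoxy}-4-hydroxyphenyl)acrylate F1 and 4-(allyloxy)-3-methoxybenzaldehyde F2. The aldehyde is converted with HC(OMe)3 and catalytic p-TsOH in MeOH into 4-(allyloxy)-3-methoxybenzaldehyde dimethyl acetal F3. F1 is treated with TiCl4 and i-Pr2NEt (one extra equivalent of each for the phenol) and then with F3 and BF3·OEt2 at low temperature. This is the known addition of such imide enolates to acetals, and it should give the β-methoxy imide F4 with C-3 set by the auxiliary in the same sense as in step 7. Camphorsulfonic acid in CH2Cl2 then ionises the benzylic methoxy group, and the ring B phenol closes ring C under thermodynamic control to trans 15.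

Step 6. Acyl transfer from the imide to the phenoxide, with loss of the auxiliary, may compete with SN2 displacement of bromide. The fallback sets out from 7 and comes back at 12, reversing the order of bond formation at the glycolate unit. Compound 7 is alkylated with bromoacetic acid (NaH, THF–DMF) to give the aryloxyacetic acid F5. Pivaloyl chloride and Et3N convert it into the mixed pivalic anhydride F6, which acylates 8 in the presence of LiCl and Et3N to give 12. Step 5 is then not needed.

Step 8. Base-induced β-elimination of the O-1 aryloxide, or endocyclic opening of the oxazolidinone ring at the hindered imide, may compete with hydride delivery to the exocyclic carbonyl. The fallback sets out from 15 and comes back at 16, separating cleavage from reduction. LiOH/H2O2 in THF–H2O at 0 °C removes the auxiliary to give the C-3 carboxylic acid F7. Isobutyl chloroformate and N-methylmorpholine at −15 °C give the mixed carbonic anhydride F8, which NaBH4 in THF–H2O reduces to 16 without touching the allyl groups or the cinnamate.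

**Further compounds**
F1 | step 7 | allyl (E)-3-(3-{2-[(R)-4-benzyl-2-oxooxazolidin-3-yl]-2-oxoethoxy}-4-hydroxyphenyl)acrylate | C=CCOC(=O)/C=C/c1ccc(O)c(OCC(=O)N2[C@H](Cc3ccccc3)COC2=O)c1
F2 | step 7 | 4-(allyloxy)-3-methoxybenzaldehyde | C=CCOc1ccc(C=O)cc1OC
F3 | step 7 | 4-(allyloxy)-3-methoxybenzaldehyde dimethyl acetal | C=CCOc1ccc(C(OC)OC)cc1OC
F4 | step 7 | β-methoxy imide, (S) at the aryloxy-bearing carbon, methoxy-bearing carbon as formed | C=CCOC(=O)/C=C/c1ccc(O)c(O[C@@H](C(OC)c2ccc(OCC=C)c(OC)c2)C(=O)N2[C@H](Cc3ccccc3)COC2=O)c1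
F5 | step 6 | aryloxyacetic acid from 7 | C=CCOC(=O)/C=C/c1ccc(OCc2ccc(OCC=C)c(OC)c2)c(OCC(=O)O)c1
F6 | step 6 | mixed pivalic anhydride of F5 | C=CCOC(=O)/C=C/c1ccc(OCc2ccc(OCC=C)c(OC)c2)c(OCC(=O)OC(=O)C(C)(C)C)c1
F7 | step 8 | C-3 carboxylic acid from 15 (trans) | COc1cc([C@H]2Oc3ccc(/C=C/C(=O)OCC=C)cc3O[C@@H]2C(=O)O)ccc1OCC=C
F8 | step 8 | mixed isobutyl carbonic anhydride of F7 | COc1cc([C@H]2Oc3ccc(/C=C/C(=O)OCC=C)cc3O[C@@H]2C(=O)OC(=O)OCC(C)C)ccc1OCC=C
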